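At early times the alpha run loses 12.1% of its starting material and shows 11.2% of target, so by 8.00 h the two readings nearly agree; later the balance opens, and the missing points count target lost.

all flasks: free enzyme 0.01 mol%

| charge | starting material | second substrate | temperature | remark | time |
|---|---|---|---|---|---|
| alpha | 0.13 M | 0.45 equiv | 28 °C | run made earlier |  |
| epsilon | 0.13 M | 0.68 equiv | 44 °C | run made earlier |  |
| beta | 0.20 M | 0.90 equiv | 28 °C | run made earlier |  |
| teal | 0.13 M | 0.900 equiv | 50 °C |  | 40 h |
| amber | 0.13 M | 0.900 equiv | 20 °C |  | 40 h |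

| run | time / h | target / % | starting material / % |
|---|---|---|---|
| alpha | 8.00 | 11.2 | 87.9 |
| alpha | 20.0 | 14.4 | 73.4 |
| alpha | 30.0 | 12.1 | 63.6 |
| alpha | 40.0 | 8.6 | 61.0 |
| alpha | 60.0 | 2.2 | 58.0 |
| alpha | 72.0 | 3.5 | 56.6 |
| epsilon | 3.00 | 12.3 | 74.3 |
| epsilon | 6.00 | 9.7 | 60.5 |
| epsilon | 10.0 | 5.8 | 49.1 |
| epsilon | 15.0 | 1.9 | 41.6 |
| epsilon | 20.0 | 1.0 | 40.4 |
| epsilon | 25.0 | 1.2 | 39.3 |
| beta | 15.0 | 22.6 | 61.5 |
| beta | 30.0 | 24.4 | 32.7 |
| beta | 40.0 | 18.6 | 25.3 |
| beta | 60.0 | 7.6 | 17.6 |
| beta | 72.0 | 2.2 | 13.0 |

(readings scatter by 1 percentage point)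

* the flask with the highest amount of target, in percent of the starting material charged ("all alike" if they lie within 1.5 percentage points) (teal / amber / all alike)
* final target, as a percentage of the starting material charged, in teal
* final target, as a percentage of the starting material charged, in amber

- the numbers in the tables scatter by 1 percentage point (one standard deviation)

Temperature comes first. The mean target in a window, times its hours, divided by the points lost in it, gives a first-order lifetime (the pseudo-first-order picture). The alpha readings from 20.0 h to 30.0 h give 11.0 h, and the epsilon readings from 3.00 h to 6.00 h give 2.01 h. Stepping by an equal factor per degree gives amber, at 20 °C, the target lifetime 25.5 h; the table also holds the same stepping for teal.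

| Flask | Temperature | Target lifetime |
|---|---|---|
| alpha | 28 °C | 11.0 h |
| epsilon | 44 °C | 2.01 h |
| amber | 20 °C | 25.5 h |
| teal | 50 °C | 1.07 h |

Epsilon's target had fallen to 1.0% by 20.0 h. If teal's making ends as early, its remaining hours are 18.7 lifetimes, and teal ends near zero.

Second substrate comes next, as the limiting reagent. The alpha readings stood at 43.4% conversion at 72.0 h, on 0.45 equiv. Amber's early rate, scaled with c(second substrate) and stepped by degree from the early readings, is 0.0156 /h. Held for 40 h, this rate gives an estimated conversion of 62.4%, against 0.900 equiv charged.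

Time comes last. Of target made evenly over a time, the share still standing is the lifetime over the time, times one minus exp(−time/lifetime): 50.5% in amber. Amber's estimate at a held rate is therefore 31.6%, and a falling rate lowers it.

The forecast gives amber, with 20% in amber and 0.5% in teal, where “the target has essentially gone by 40 h”.

    free enzyme → unfolded enzyme (k = 5.10 × 10⁻⁶ /min, Ea = 197 kJ/mol)
    starting material + free enzyme ⇌ starting complex (K = 7.50 /M, k = 220 /M/min, Ea = 58.0 kJ/mol, ΔH = −33.0 kJ/mol)
    second substrate + starting complex ⇌ ternary complex (K = 31.0 /M, k = 5800 /M/min, Ea = 49.0 kJ/mol, ΔH = 40.0 kJ/mol)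
    ternary complex → free enzyme + target (k = 2.90 /min, Ea = 72.0 kJ/mol)
    target → over-reaction product (k = 4.20 × 10⁻⁴ /min, Ea = 99.0 kJ/mol)
    (constants at 20 °C)

Amber holds 21.9% and teal 0%, so amber has the most. At 18.3 h amber makes target 2.54 times faster than it uses it up. With 64.2% of its starting material left at 40.0 h, amber keeps 61.2% of what it converted as target, against the reckoned share of 50.5% from a lifetime of 25.5 h. A neighbour flask, amber with 0.04 mol% of free enzyme, converts 78.3% and keeps 52.9% of it as target.

The readings were generated by integration from invented constants, noise included.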